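C2–C3 of the dihydrofuran is cut first (after the O-protecting groups), then N2, the benzyl ether O–CH2 and the C3a–CH2 bond, leading to a ring A pyranone, a ring B aldehyde and a benzyl alcohol.
The target is a 2,3-dihydro-4H-furo[3,2-c]pyran-4-one: O1–C2(catechol)–C3(ring B through C6')–C3a–C7a, with C3a/C7a shared with pyranone ring A; ring B is the pendant 4-hydroxy-2-pyranone.
Feature used: C3 lies between two pyranone sp2 carbons (C3a, C6') and C2 is a benzylic ether carbon on O1, so C3 can be a diaryl-type rhodium carbene that inserts into the benzylic C–H of a 4-O-benzyl ether on ring A.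
Forward: ring A (acylketene cyclisation) and ring B aldehyde 12 are made separately and joined through the CH2 that becomes C3 (14), followed by O-benzylation (18) and diazo transfer (19); the dihydrofuran closes last.
Stereochemistry: C2 (R) and C3 (S) form together, cis, in the catalyst-controlled insertion; no base is used afterwards, since C3–H is acidic and O1 is a good leaving group.

Key step: step 12

Abbreviations: TBS = tert-butyldimethylsilyl, TBSO = tert-butyldimethylsilyloxy, MOM = methoxymethyl, p-ABSA = 4-acetamidobenzenesulfonyl azide, Rh2(PTAD)4 = Rh2[O2CCH(1-adamantyl)(N-phthalimido)]4.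

The sense of induction of Rh2(PTAD)4 with a carbene flanked by two pyranones is shown by a test insertion, and in step 12 whichever catalyst enantiomer delivers (2R,3S)-20 is taken.

Step 1
Reactants: 1 3,4-dihydroxybenzoic acid
Product: 3 3,4-bis(tert-butyldimethylsilyloxy)benzoic acid, via silyl ester 2 (not isolated)
Conditions: TBSCl (3.5 equiv), imidazole, DMF, 23 °C; then AcOH/THF/H2O, 23 °C
Reagents that add atoms: tert-butyldimethylsilyl chloride (TBSCl), CC(C)(C)[Si](C)(C)Cl
Why: Silyl ether formation with TBSCl/imidazole covers both phenols and the acid, and aqueous acetic acid then hydrolyses only the labile silyl ester because aryl silyl ethers withstand weak acid.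

Step 2
Reactants: 3 3,4-bis(tert-butyldimethylsilyloxy)benzoic acid; 4 2,2,6-trimethyl-4H-1,3-dioxin-4-one
Product: 6 6-{2-[3,4-bis(TBSO)phenyl]-2-oxoethyl}-2,2-dimethyl-4H-1,3-dioxin-4-one, via acid chloride 5 (not isolated)
Conditions: (COCl)2, cat. DMF, CH2Cl2, 0 to 23 °C, evaporate; then added to 4 (2.2 equiv)/LiN(SiMe3)2 (2.2 equiv), THF, −78 °C; aq. NH4Cl
Reagents that add atoms: none
Why: The acid chloride C-acylates the lithium dienolate of 4 at its terminal carbon (vinylogous Claisen-type acylation of a dioxinone dienolate), the second equivalent of dienolate taking up the acidic proton of the diketone product.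

Step 3
Reactants: 6 6-{2-[3,4-bis(TBSO)phenyl]-2-oxoethyl}-2,2-dimethyl-4H-1,3-dioxin-4-one
Product: 8 6-[3,4-bis(TBSO)phenyl]-4-hydroxy-2H-pyran-2-one (ring A pyranone), via acylketene 7 (not isolated)
Conditions: toluene, 110 °C
Reagents that add atoms: none
Why: Thermal retro-[4+2] loss of acetone gives an acylketene that is trapped by the enol oxygen of the aryl ketone (acylketene cyclisation to a 4-hydroxy-2-pyranone) under neutral conditions that spare the silyl ethers.

Step 4
Reactants: 9 4-hydroxy-6-methyl-2H-pyran-2-one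
Product: 10 4-(methoxymethoxy)-6-methyl-2H-pyran-2-one
Conditions: MOMCl, i-Pr2NEt, CH2Cl2, 0 to 23 °C
Reagents that add atoms: chloromethyl methyl ether (MOMCl), COCCl
Why: O-Alkylation of the acidic 4-hydroxyl with the hard electrophile MOMCl and a hindered amine base should give the vinylogous MOM ester at O4 (ether formation by O-alkylation).

Step 5
Reactants: 10 4-(methoxymethoxy)-6-methyl-2H-pyran-2-one
Product: 11 6-[(E)-2-(dimethylamino)ethenyl]-4-(methoxymethoxy)-2H-pyran-2-one
Conditions: Me2NCH(OMe)2 (3 equiv), DMF, 100 °C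
Reagents that add atoms: N,N-dimethylformamide dimethyl acetal, COC(OC)N(C)C
Why: The 6-methyl group is a vinylogous C–H acid and should condense with the formamide acetal to the push–pull (E)-enamine (enamination of an activated methyl group) under non-acidic conditions that the MOM group tolerates.

Step 6
Reactants: 11 6-[(E)-2-(dimethylamino)ethenyl]-4-(methoxymethoxy)-2H-pyran-2-one
Product: 12 4-(methoxymethoxy)-2-oxo-2H-pyran-6-carbaldehyde
Conditions: NaIO4 (3 equiv), THF/H2O, 23 °C
Reagents that add atoms: sodium periodate NaIO4, [Na+].[O-]I(=O)(=O)=O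
Why: Periodate cleaves the electron-rich enamine C=C bond to the aldehyde and DMF (oxidative cleavage of an enamine) at near-neutral pH, which the vinylogous MOM ester should survive.

Step 7
Reactants: 8 6-[3,4-bis(TBSO)phenyl]-4-hydroxy-2H-pyran-2-one; 12 4-(methoxymethoxy)-2-oxo-2H-pyran-6-carbaldehyde
Product: 14 6-[3,4-bis(TBSO)phenyl]-4-hydroxy-3-{[4-(methoxymethoxy)-2-oxo-2H-pyran-6-yl]methyl}-2H-pyran-2-one, via alkylidene pyrandione 13 (not isolated)
Conditions: diethyl 2,6-dimethyl-1,4-dihydropyridine-3,5-dicarboxylate (Hantzsch ester, 1.1 equiv), L-proline (20 mol %), CH2Cl2, 23 °C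
Reagents that add atoms: none
Why: Proline-catalysed Knoevenagel condensation at the nucleophilic C3 of the 4-hydroxypyranone gives a strongly electrophilic alkylidene dione that the Hantzsch ester should reduce by conjugate hydride transfer faster than a second pyranone adds (three-component reductive alkylation), installing the CH2 that becomes C3.

Step 8
Reactants: 15 3,4-dihydroxybenzaldehyde
Product: 16 3,4-bis(tert-butyldimethylsilyloxy)benzaldehyde
Conditions: TBSCl (2.4 equiv), imidazole, DMF, 23 °C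
Reagents that add atoms: tert-butyldimethylsilyl chloride (TBSCl), CC(C)(C)[Si](C)(C)Cl
Why: Routine silyl ether formation on both phenols with TBSCl/imidazole, the aldehyde being inert.

Step 9
Reactants: 16 3,4-bis(tert-butyldimethylsilyloxy)benzaldehyde
Product: 17 [3,4-bis(tert-butyldimethylsilyloxy)phenyl]methanol
Conditions: NaBH4, THF/MeOH, 0 °C
Reagents that add atoms: none
Why: Borohydride reduction of the aryl aldehyde to the benzylic alcohol at 0 °C, conditions under which aryl TBS ethers are retained.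

Step 10
Reactants: 14 6-[3,4-bis(TBSO)phenyl]-4-hydroxy-3-{[4-(methoxymethoxy)-2-oxo-2H-pyran-6-yl]methyl}-2H-pyran-2-one; 17 [3,4-bis(tert-butyldimethylsilyloxy)phenyl]methanol
Product: 18 4-{[3,4-bis(TBSO)phenyl]methoxy}-6-[3,4-bis(TBSO)phenyl]-3-{[4-(methoxymethoxy)-2-oxo-2H-pyran-6-yl]methyl}-2H-pyran-2-one
Conditions: PPh3, diisopropyl azodicarboxylate, THF, 0 to 23 °C
Reagents that add atoms: none
Why: Mitsunobu reaction, in which the 4-hydroxypyranone, about as acidic as a carboxylic acid, is alkylated at O4 by the activated primary benzylic alcohol under neutral conditions, avoiding an unstable electron-rich benzyl halide.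

Step 11
Reactants: 18 4-{[3,4-bis(TBSO)phenyl]methoxy}-6-[3,4-bis(TBSO)phenyl]-3-{[4-(methoxymethoxy)-2-oxo-2H-pyran-6-yl]methyl}-2H-pyran-2-one
Product: 19 4-{[3,4-bis(TBSO)phenyl]methoxy}-6-[3,4-bis(TBSO)phenyl]-3-{diazo[4-(methoxymethoxy)-2-oxo-2H-pyran-6-yl]methyl}-2H-pyran-2-one
Conditions: p-ABSA (1.3 equiv), DBU (1.5 equiv), anhydrous MeCN, 0 °C, dark; rapid cold chromatography, used at once
Reagents that add atoms: 4-acetamidobenzenesulfonyl azide (p-ABSA), CC(=O)Nc1ccc(cc1)S(=O)(=O)N=[N+]=[N-]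
Why: Proposed new method: DBU should deprotonate the bridging CH2, whose anion is delocalised as an extended dienolate through ring B to its lactone carbonyl and is further stabilised by ring A, and this carbanion should add to the terminal nitrogen of the sulfonyl azide to give a triazenyl anion that loses the sulfonamide after proton transfer, leaving a diazo group stabilised by the same conjugation; the closest known reaction type is Regitz diazo transfer with p-ABSA/DBU to benzylic C–H acids such as aryl acetates, benzyl azoles and anthrone.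

Step 12
Reactants: 19 4-{[3,4-bis(TBSO)phenyl]methoxy}-6-[3,4-bis(TBSO)phenyl]-3-{diazo[4-(methoxymethoxy)-2-oxo-2H-pyran-6-yl]methyl}-2H-pyran-2-one
Product: 20 cis-(2R,3S)-2,6-bis[3,4-bis(TBSO)phenyl]-3-[4-(methoxymethoxy)-2-oxo-2H-pyran-6-yl]-2,3-dihydro-4H-furo[3,2-c]pyran-4-one
Conditions: Rh2(PTAD)4 (1 mol %, the enantiomer found to give 20), CH2Cl2, 4 Å molecular sieves, −20 to 23 °C, slow addition of cold 19
Reagents that add atoms: none
Why: The dirhodium carboxylate takes N2 out of 19 and gives an electrophilic rhodium carbene at the future C3, which accepts the hydridic benzylic C–H of the O1–CH2–aryl group through a three-centre, hydride-transfer-like transition state and forms C2–C3 in the same event. The closest known reaction type is the dirhodium-carboxylate-catalysed enantioselective intramolecular C–H insertion of diaryl (donor/donor) carbenes into benzylic ethers, which gives cis-2,3-diaryl-2,3-dihydrobenzofurans. The dihydrofuran closes by 1,5-insertion, the carbene carbon, C3a, C7a, O1 and the benzylic carbon making up the five-membered ring, whereas attack of O1 or of the lactone carbonyl on the carbene would need a four-membered ring. C3 (S) is set by the carbene face left open by the phthalimido/adamantyl pocket of the catalyst, and C2 (R) by which of the two enantiotopic benzylic hydrogens is delivered in that same transition state, where the C2 aryl group lies on the side of ring B and away from the carboxylate wall, hence cis. The step needs site selectivity, cis selectivity and one absolute sense: the ether oxygen and the para-silyloxy group activate the only C–H within 1,5 reach, the two ring substituents on the carbene carbon slow azine and dimer formation, and kinetic control holds because neither acid nor base acts on the acidic C3–H afterwards.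

Step 13
Reactants: 20 cis-(2R,3S)-2,6-bis[3,4-bis(TBSO)phenyl]-3-[4-(methoxymethoxy)-2-oxo-2H-pyran-6-yl]-2,3-dihydro-4H-furo[3,2-c]pyran-4-one
Product: 21 cis-(2R,3S)-2,6-bis[3,4-bis(TBSO)phenyl]-3-(4-hydroxy-2-oxo-2H-pyran-6-yl)-2,3-dihydro-4H-furo[3,2-c]pyran-4-one
Conditions: 1 M aq. HCl, THF, 0 to 23 °C
Reagents that add atoms: none
Why: Acetal hydrolysis, in which the MOM group on a vinylogous carboxylic acid oxygen is released by dilute acid through loss of the pyranone as a good leaving group, at a temperature too low to ionise the C2–O1 bond or cleave aryl silyl ethers.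

Step 14
Reactants: 21 cis-(2R,3S)-2,6-bis[3,4-bis(TBSO)phenyl]-3-(4-hydroxy-2-oxo-2H-pyran-6-yl)-2,3-dihydro-4H-furo[3,2-c]pyran-4-one
Product: 22 (2R,3S)-2,6-bis(3,4-dihydroxyphenyl)-3-(4-hydroxy-2-oxo-2H-pyran-6-yl)-2,3-dihydro-4H-furo[3,2-c]pyran-4-one (target)
Conditions: HF·pyridine, pyridine, THF, 0 to 23 °C, argon
Reagents that add atoms: none
Why: Silyl ether cleavage by pyridine-buffered HF breaks the four aryl Si–O bonds through Si–F bond formation without free phenoxide or strong base, so neither quinone-methide opening at C2 nor deprotonation at C3 should scramble the cis stereocentres.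

Compound list
1 | 3,4-dihydroxybenzoic acid | OC(=O)c1ccc(O)c(O)c1 | starting material
2 | tert-butyldimethylsilyl 3,4-bis(tert-butyldimethylsilyloxy)benzoate | CC(C)(C)[Si](C)(C)OC(=O)c1ccc(O[Si](C)(C)C(C)(C)C)c(O[Si](C)(C)C(C)(C)C)c1 | intermediate (not isolated)
3 | 3,4-bis(tert-butyldimethylsilyloxy)benzoic acid | OC(=O)c1ccc(O[Si](C)(C)C(C)(C)C)c(O[Si](C)(C)C(C)(C)C)c1 | intermediate
4 | 2,2,6-trimethyl-4H-1,3-dioxin-4-one | CC1=CC(=O)OC(C)(C)O1 | starting material
5 | 3,4-bis(tert-butyldimethylsilyloxy)benzoyl chloride | ClC(=O)c1ccc(O[Si](C)(C)C(C)(C)C)c(O[Si](C)(C)C(C)(C)C)c1 | intermediate (not isolated)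
6 | 6-{2-[3,4-bis(TBSO)phenyl]-2-oxoethyl}-2,2-dimethyl-4H-1,3-dioxin-4-one | CC1(C)OC(=O)C=C(CC(=O)c2ccc(O[Si](C)(C)C(C)(C)C)c(O[Si](C)(C)C(C)(C)C)c2)O1 | intermediate
7 | 5-[3,4-bis(TBSO)phenyl]-3,5-dioxopent-1-en-1-one (acylketene) | O=C=CC(=O)CC(=O)c1ccc(O[Si](C)(C)C(C)(C)C)c(O[Si](C)(C)C(C)(C)C)c1 | intermediate (not isolated)
8 | 6-[3,4-bis(TBSO)phenyl]-4-hydroxy-2H-pyran-2-one (ring A pyranone) | O=c1cc(O)cc(-c2ccc(O[Si](C)(C)C(C)(C)C)c(O[Si](C)(C)C(C)(C)C)c2)o1 | intermediate
9 | 4-hydroxy-6-methyl-2H-pyran-2-one | Cc1cc(O)cc(=O)o1 | starting material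
10 | 4-(methoxymethoxy)-6-methyl-2H-pyran-2-one | COCOc1cc(C)oc(=O)c1 | intermediate
11 | 6-[(E)-2-(dimethylamino)ethenyl]-4-(methoxymethoxy)-2H-pyran-2-one | COCOc1cc(/C=C/N(C)C)oc(=O)c1 | intermediate
12 | 4-(methoxymethoxy)-2-oxo-2H-pyran-6-carbaldehyde (ring B aldehyde) | COCOc1cc(C=O)oc(=O)c1 | intermediate
13 | 6-[3,4-bis(TBSO)phenyl]-3-{[4-(methoxymethoxy)-2-oxo-2H-pyran-6-yl]methylidene}-2H-pyran-2,4(3H)-dione | O=C1OC(c2ccc(O[Si](C)(C)C(C)(C)C)c(O[Si](C)(C)C(C)(C)C)c2)=CC(=O)C1=Cc1cc(OCOC)cc(=O)o1 | intermediate (not isolated)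
14 | 6-[3,4-bis(TBSO)phenyl]-4-hydroxy-3-{[4-(methoxymethoxy)-2-oxo-2H-pyran-6-yl]methyl}-2H-pyran-2-one | COCOc1cc(Cc2c(O)cc(-c3ccc(O[Si](C)(C)C(C)(C)C)c(O[Si](C)(C)C(C)(C)C)c3)oc2=O)oc(=O)c1 | intermediate
15 | 3,4-dihydroxybenzaldehyde | O=Cc1ccc(O)c(O)c1 | starting material
16 | 3,4-bis(tert-butyldimethylsilyloxy)benzaldehyde | O=Cc1ccc(O[Si](C)(C)C(C)(C)C)c(O[Si](C)(C)C(C)(C)C)c1 | intermediate
17 | [3,4-bis(tert-butyldimethylsilyloxy)phenyl]methanol | OCc1ccc(O[Si](C)(C)C(C)(C)C)c(O[Si](C)(C)C(C)(C)C)c1 | intermediate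
18 | 4-{[3,4-bis(TBSO)phenyl]methoxy}-6-[3,4-bis(TBSO)phenyl]-3-{[4-(methoxymethoxy)-2-oxo-2H-pyran-6-yl]methyl}-2H-pyran-2-one | COCOc1cc(Cc2c(OCc3ccc(O[Si](C)(C)C(C)(C)C)c(O[Si](C)(C)C(C)(C)C)c3)cc(-c3ccc(O[Si](C)(C)C(C)(C)C)c(O[Si](C)(C)C(C)(C)C)c3)oc2=O)oc(=O)c1 | intermediate
19 | 4-{[3,4-bis(TBSO)phenyl]methoxy}-6-[3,4-bis(TBSO)phenyl]-3-{diazo[4-(methoxymethoxy)-2-oxo-2H-pyran-6-yl]methyl}-2H-pyran-2-one | COCOc1cc(C(=[N+]=[N-])c2c(OCc3ccc(O[Si](C)(C)C(C)(C)C)c(O[Si](C)(C)C(C)(C)C)c3)cc(-c3ccc(O[Si](C)(C)C(C)(C)C)c(O[Si](C)(C)C(C)(C)C)c3)oc2=O)oc(=O)c1 | intermediate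
20 | cis-(2R,3S)-2,6-bis[3,4-bis(TBSO)phenyl]-3-[4-(methoxymethoxy)-2-oxo-2H-pyran-6-yl]-2,3-dihydro-4H-furo[3,2-c]pyran-4-one | O=c1cc(OCOC)cc([C@H]2c3c(cc(-c4ccc(O[Si](C)(C)C(C)(C)C)c(O[Si](C)(C)C(C)(C)C)c4)oc3=O)O[C@H]2c2ccc(O[Si](C)(C)C(C)(C)C)c(O[Si](C)(C)C(C)(C)C)c2)o1 | intermediate
21 | cis-(2R,3S)-2,6-bis[3,4-bis(TBSO)phenyl]-3-(4-hydroxy-2-oxo-2H-pyran-6-yl)-2,3-dihydro-4H-furo[3,2-c]pyran-4-one | O=c1cc(O)cc([C@H]2c3c(cc(-c4ccc(O[Si](C)(C)C(C)(C)C)c(O[Si](C)(C)C(C)(C)C)c4)oc3=O)O[C@H]2c2ccc(O[Si](C)(C)C(C)(C)C)c(O[Si](C)(C)C(C)(C)C)c2)o1 | intermediate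
22 | (2R,3S)-2,6-bis(3,4-dihydroxyphenyl)-3-(4-hydroxy-2-oxo-2H-pyran-6-yl)-2,3-dihydro-4H-furo[3,2-c]pyran-4-one | O=c1cc(O)cc([C@H]2c3c(cc(-c4ccc(O)c(O)c4)oc3=O)O[C@H]2c2ccc(O)c(O)c2)o1 | target

Total step count: 14.
Longest linear sequence: 9 steps (steps 1, 2, 3, 7, 10, 11, 12, 13, 14; the branch from 9 through steps 4, 5, 6 is equally long).

Steps most likely to fail

Step 11. The bridging CH2 may be deprotonated too little by DBU, or the crowded carbanion may capture the sulfonyl azide too slowly, so that base-induced loss of aryl silyl ethers overtakes diazo transfer. The fallback builds the diazo carbon at the ketone oxidation level; it sets out from aldehyde 12 (partners 8 and 17) and comes back to the route at 19. Pinnick oxidation of 12 (NaClO2, NaH2PO4, 2-methyl-2-butene, t-BuOH/H2O) should give 4-(methoxymethoxy)-2-oxo-2H-pyran-6-carboxylic acid F1. Dicyclohexylcarbodiimide and 4-(dimethylamino)pyridine in CH2Cl2 should couple F1 with 8 to the 4-O-acyl enol ester F2, which is not isolated and should rearrange under the same catalyst by O-to-C acyl shift to the 3-aroyl-4-hydroxypyranone F3. Mitsunobu reaction of F3 with 17 (PPh3, diisopropyl azodicarboxylate) should give the benzyl ether ketone F4. Condensation with TsNHNH2 (cat. acid, MeOH/THF, low temperature to limit displacement of the 4-alkoxy group) should give the N-tosylhydrazone F5, and Bamford–Stevens elimination of sulfinate with NaH in THF should give 19.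

Step 12. Facial selectivity at the carbene carbon may be poor because the chiral pocket has to tell apart two flat pyranone substituents, and ring closure of the diazo group onto a pyranone C=C may compete before nitrogen loss. The fallback moves the source of absolute configuration from the catalyst to a separation; it sets out from 19 and comes back at 20. Achiral Rh2(OAc)4 in CH2Cl2 should still give the cis product through the same concerted insertion, as the racemate of 20 and its (2S,3R)-enantiomer F6, and preparative chromatography on a chiral stationary phase (amylose tris(3,5-dimethylphenylcarbamate)) should deliver 20.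

Step 5. Enamine formation at the weakly acidic 6-methyl group may be sluggish, and at the temperature required liberated amine may attack the pyranone ring. The fallback oxidises the methyl group through its anion; it sets out from 10 and comes back at 12, by-passing 11. Lateral deprotonation of 10 with LiN(SiMe3)2 (THF, −78 °C) and hydroxylation of the dienolate with (camphorsulfonyl)oxaziridine should give 6-(hydroxymethyl)-4-(methoxymethoxy)-2H-pyran-2-one F7, which MnO2 in CH2Cl2 should oxidise to 12.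

Further compounds
F1 | step 11 | 4-(methoxymethoxy)-2-oxo-2H-pyran-6-carboxylic acid | COCOc1cc(C(=O)O)oc(=O)c1
F2 | step 11 | 4-O-acyl enol ester: 6-[3,4-bis(TBSO)phenyl]-2-oxo-2H-pyran-4-yl 4-(methoxymethoxy)-2-oxo-2H-pyran-6-carboxylate | COCOc1cc(C(=O)Oc2cc(-c3ccc(O[Si](C)(C)C(C)(C)C)c(O[Si](C)(C)C(C)(C)C)c3)oc(=O)c2)oc(=O)c1
F3 | step 11 | 3-aroyl-4-hydroxypyranone: 6-[3,4-bis(TBSO)phenyl]-4-hydroxy-3-[4-(methoxymethoxy)-2-oxo-2H-pyran-6-carbonyl]-2H-pyran-2-one | COCOc1cc(C(=O)c2c(O)cc(-c3ccc(O[Si](C)(C)C(C)(C)C)c(O[Si](C)(C)C(C)(C)C)c3)oc2=O)oc(=O)c1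
F4 | step 11 | benzyl ether ketone: 4-{[3,4-bis(TBSO)phenyl]methoxy}-6-[3,4-bis(TBSO)phenyl]-3-[4-(methoxymethoxy)-2-oxo-2H-pyran-6-carbonyl]-2H-pyran-2-one | COCOc1cc(C(=O)c2c(OCc3ccc(O[Si](C)(C)C(C)(C)C)c(O[Si](C)(C)C(C)(C)C)c3)cc(-c3ccc(O[Si](C)(C)C(C)(C)C)c(O[Si](C)(C)C(C)(C)C)c3)oc2=O)oc(=O)c1
F5 | step 11 | N-tosylhydrazone of F4 | COCOc1cc(C(=NNS(=O)(=O)c2ccc(C)cc2)c2c(OCc3ccc(O[Si](C)(C)C(C)(C)C)c(O[Si](C)(C)C(C)(C)C)c3)cc(-c3ccc(O[Si](C)(C)C(C)(C)C)c(O[Si](C)(C)C(C)(C)C)c3)oc2=O)oc(=O)c1
F6 | step 12 | (2S,3R)-enantiomer of 20 | O=c1cc(OCOC)cc([C@@H]2c3c(cc(-c4ccc(O[Si](C)(C)C(C)(C)C)c(O[Si](C)(C)C(C)(C)C)c4)oc3=O)O[C@@H]2c2ccc(O[Si](C)(C)C(C)(C)C)c(O[Si](C)(C)C(C)(C)C)c2)o1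
F7 | step 5 | 6-(hydroxymethyl)-4-(methoxymethoxy)-2H-pyran-2-one | COCOc1cc(CO)oc(=O)c1
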